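The epsilon run flattens near 16.0% and the beta run near 29.0%, and beta differs from epsilon by having twice the c(partner).

| flask | starting material | partner | remark | time |
|---|---|---|---|---|
| beta | 0.085 M | 0.17 M | run made earlier |  |
| eta | 0.057 M | 0.17 M | run made earlier |  |
| theta | 0.13 M | 0.17 M | run made earlier |  |
| epsilon | 0.085 M | 0.085 M | run made earlier |  |
| south | 0.085 M (fed, over 3.0 min) | 0.170 M | all else is in the flask from the start; the feed brings no volume worth counting | 4.0 min |
| west | 0.085 M | 0.170 M | everything together at the start | 4.0 min |
| north-west | 0.085 M | 0.170 M (fed, over 3.0 min) | all else is in the flask from the start; the feed brings no volume worth counting | 4.0 min |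

| run | time / min | first product / % |
|---|---|---|
| beta | 0.200 | 15 |
| beta | 0.333 | 21 |
| beta | 0.667 | 28 |
| beta | 1.33 | 30 |
| beta | 2.50 | 28 |
| eta | 0.500 | 25 |
| eta | 1.00 | 31 |
| eta | 1.33 | 30 |
| eta | 2.00 | 29 |
| eta | 2.50 | 29 |
| theta | 0.200 | 18 |
| theta | 0.667 | 24 |
| theta | 1.00 | 28 |
| theta | 1.50 | 29 |
| theta | 2.50 | 24 |
| epsilon | 0.500 | 12 |
| epsilon | 1.00 | 18 |
| epsilon | 1.33 | 17 |
| epsilon | 2.00 | 15 |
| epsilon | 2.50 | 16 |

(scatter of a reading: 1.5 percentage points)



- which flask leads in amount of first product, in percent of the starting material charged ("all alike" within 1.5 percentage points) (south / west / north-west / all alike)
- how much first product is there at the end, in percent of the starting material charged: south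
- how much first product is there at the end, in percent of the starting material charged: west
- how much first product is there at the end, in percent of the starting material charged: north-west

I read the tables column against column. Eta, at 0.057 M of starting material, and theta, at 0.13 M, both read 29% at their fourth row, so at those rows the reading does not follow c(starting material). A pseudo-first-order capture by a partner that dies on its own clock would behave this way. I therefore define the capture number, 0.342: the capture rate per starting material summed over the partner's life, read from a plateau as the logarithm of one over the fraction left. Epsilon gives 0.174, so beta's number reads twice epsilon's, in step with the partner charge. The first beta row stands near half the plateau at 0.200 min, which reads as a partner lifetime of 0.289 min.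

Now I solve both ends. West has beta's charges, all in at the start, so the capture number simply hands back 29.0%. In north-west I take the summed exposure as unchanged by feeding the partner, so I expect the same. In south the feed of starting material lasts 3.0 min, far longer than the lifetime, so the partner meets what has arrived during its life, and the capture number times lifetime over feed time gives a captured fraction of 3.29%. This is my own reckoning, not a reading.

The forecast says all alike, with 29%, 29% and 29%, and differs from me on south: “The reversible picture is the simplest without an unseen side reaction”.

The simulation puts north-west ahead, at 29.0%, with west at 26.2% and south at 5.59%.

    first product + by-product → side product (k = 0.0381 L mol⁻¹ s⁻¹)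
    partner + first product → bis adduct + by-product (k = 0.0225 L mol⁻¹ s⁻¹)
    starting material + partner → first product + by-product (k = 0.114 L mol⁻¹ s⁻¹)
    partner + bis adduct → triple product + by-product (k = 0.0482 L mol⁻¹ s⁻¹)
    partner → decomposed reagent (k = 0.0384 s⁻¹)

Taking the partner's decay out of the north-west and south pair shrinks their gap from 23 percentage points to 3.5 points, the largest single effect. South's 5.59% stands above my 3.29%, but far from the forecast's 29%. With 0.68 M of partner in a flask like north-west, the capture number scales to 1.37, so I expect 25.4% of the starting material left, and that flask holds 17.5% of starting material after 4.00 min.

All runs stem from a simulated flask for substances that don't exist.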